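The synthesis rests on cutting the two biaryl bonds between C3/C6 of the central ring (C1/C2 carry the acyloxy groups, C4/C5 the hydroxyls) and the two 4-hydroxyphenyl rings. C3 and C6 are para, carry identical aryl rings and are interchanged by the symmetry axis bisecting the C1–C2 and C4–C5 bonds. One twofold Suzuki–Miyaura coupling therefore forms both bonds without any site selectivity. The precursor is a hexasubstituted 3,6-dibromobenzene whose four oxygens are already sorted into adjacent pairs: O1/O2 as benzyl ethers, O4/O5 as TBS ethers. Hydrogenolysis, double acylation with a (4S,5S)-epoxy-ynoic acid, Lindlar reduction and fluoride desilylation follow.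

Key step: step 5

Remark: both acyl residues are read from the SMILES as (2Z,4S,5S) with trans epoxides; reactions at equivalent groups are written as single transformations, and only the monoarylated bromide of the key step is numbered, because it must re-enter the catalytic cycle.

Step 1
Reactants: 1 3,4-bis(benzyloxy)benzaldehyde
Product: 3 3,4-bis(benzyloxy)phenol, via aryl formate 2 (not isolated)
Conditions: mCPBA, CH2Cl2, 0 °C → rt; NaHCO3 wash; then K2CO3 (cat.), MeOH, rt
Reagents that add atoms: mCPBA, O=C(OO)c1cccc(Cl)c1
Why: Baeyer–Villiger oxidation, in which the electron-rich 3,4-dialkoxyaryl group of the Criegee adduct migrates in preference to hydride to give formate 2, which base-catalysed methanolysis cleaves; a peracid is used because the alkaline-peroxide Dakin reaction needs a free ortho or para hydroxyl, which 1 lacks.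

Step 2
Reactants: 3 3,4-bis(benzyloxy)phenol
Product: 5 4,5-bis(benzyloxy)benzene-1,2-diol, via ortho-quinone 4 (not isolated)
Conditions: IBX (1.1 equiv), DMF, rt; then aq Na2S2O4, rt, under Ar
Reagents that add atoms: IBX, O=C1OI(=O)(O)c2ccccc12
Why: IBX-mediated ortho-oxygenation of an electron-rich phenol, in which the phenol binds to iodine(V) and oxygen is delivered intramolecularly to the less hindered ortho carbon C6 (para to a benzyloxy group) rather than to C2 between two oxygens, and the stable vinylogous-ester quinone 4 is then reduced by dithionite.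

Step 3
Reactants: 5 4,5-bis(benzyloxy)benzene-1,2-diol
Product: 6 1,2-bis(benzyloxy)-4,5-bis(tert-butyldimethylsilyloxy)benzene
Conditions: TBSCl (2.5 equiv), imidazole (5 equiv), DMF, rt, under Ar
Reagents that add atoms: TBSCl, CC(C)(C)[Si](C)(C)Cl
Why: Routine imidazole-promoted silylation of a catechol; two open-chain TBS ethers are preferred to a five-membered cyclic silylene because that strained O–Si–O ring is opened by mild base and would be the weak point of step 5, and all four silyl groups of the later intermediates then fall in one fluoride step.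

Step 4
Reactants: 6 1,2-bis(benzyloxy)-4,5-bis(tert-butyldimethylsilyloxy)benzene
Product: 7 1,2-bis(benzyloxy)-3,6-dibromo-4,5-bis(tert-butyldimethylsilyloxy)benzene
Conditions: NBS (2.1 equiv), CH2Cl2/MeCN, 0 °C → rt, dark
Reagents that add atoms: NBS, O=C1CCC(=O)N1Br
Why: Electrophilic aromatic bromination, well known for 1,2,4,5-tetraalkoxybenzenes, at the only two free positions of the core, each ortho to a benzyloxy and a silyloxy group and far more activated than the benzyl phenyl rings, while dry and dark conditions suppress oxidation to a quinone and radical benzylic bromination.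

Step 5
Reactants: 7 1,2-bis(benzyloxy)-3,6-dibromo-4,5-bis(tert-butyldimethylsilyloxy)benzene; 8 4-(tert-butyldimethylsilyloxy)phenylboronic acid (3 equiv)
Product: 10 2',3'-bis(benzyloxy)-4,4'',5',6'-tetrakis(tert-butyldimethylsilyloxy)-1,1':4',1''-terphenyl, via monoarylated bromide 9 (not isolated)
Conditions: Pd(OAc)2 (5 mol %), SPhos (10 mol %), powdered K3PO4 (5 equiv), degassed toluene, no added water, 90 °C
Reagents that add atoms: none
Why: Each cycle runs through oxidative addition of monoligated SPhos–Pd(0) into a C–Br bond, transmetalation from the phosphate-activated boronate of 8 and reductive elimination, so bromide 9 forms first and re-enters the same cycle to give 10. The closest known reaction type is the Suzuki–Miyaura coupling of electron-rich 2,6-dioxygenated aryl bromides with unhindered arylboronic acids under bulky dialkylbiarylphosphine ligation, and each new biaryl is only di-ortho-substituted because 8 has no ortho group. No ring is closed and no stereocentre is created, and the new axes are not stereogenic since the outer rings are symmetric about them. No site selectivity is needed because C3 and C6 are symmetry-equivalent and hold the only carbon–halogen bonds, so the sole demand is complete twofold conversion, which excess 8 and a long-lived catalyst should secure. Chemoselectivity rests on the substrate: the benzyl ethers are inert, and solid K3PO4 in toluene keeps dissolved base low enough for the aryl TBS ethers, the two on the core being shielded further by their neighbours. The O1/O2 versus O4/O5 distinction is untouched because it is stored in the benzyl/silyl pattern fixed before any arene arrives.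

Step 6
Reactants: 10 2',3'-bis(benzyloxy)-4,4'',5',6'-tetrakis(tert-butyldimethylsilyloxy)-1,1':4',1''-terphenyl
Product: 11 4,4'',5',6'-tetrakis(tert-butyldimethylsilyloxy)-1,1':4',1''-terphenyl-2',3'-diol
Conditions: H2 (1 atm), 10% Pd/C, EtOAc, rt; filtered under Ar and used at once
Reagents that add atoms: none
Why: Heterogeneous hydrogenolysis of aryl benzyl ethers, to which aryl TBS ethers are inert in an aprotic solvent and for which no other reducible group is present, unmasks exactly the O1/O2 pair so that the diacylation needs no selectivity.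

Step 7
Reactants: 12 (E)-but-2-en-1-ol (crotyl alcohol)
Product: 13 (2S,3S)-2,3-epoxybutan-1-ol (trans)
Conditions: Ti(OiPr)4 (5 mol %), L-(+)-DIPT (6 mol %), anhydrous TBHP, 4 Å MS, CH2Cl2, −20 °C; non-aqueous work-up
Reagents that add atoms: tert-butyl hydroperoxide, CC(C)(C)OO
Why: Sharpless asymmetric epoxidation, in which the L-(+)-tartrate–titanium complex delivers oxygen to the alkene face that gives the (2S,3S) epoxide, the E geometry fixing the trans relationship and the ligand the absolute configuration of the future C4 and C5; the work-up is non-aqueous because 13 is small and water-soluble.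

Step 8
Reactants: 13 (2S,3S)-2,3-epoxybutan-1-ol
Product: 14 (2R,3S)-2,3-epoxybutanal
Conditions: TPAP (5 mol %), NMO (1.5 equiv), 4 Å MS, CH2Cl2, rt; silica plug, kept as CH2Cl2 solution
Reagents that add atoms: none
Why: Ley–Griffith oxidation, established for 2,3-epoxy alcohols, is neutral and needs only a filtration, so the volatile, water-soluble aldehyde is obtained in solution without epimerisation (the C2 descriptor becomes R only through the CIP priorities).

Step 9
Reactants: 14 (2R,3S)-2,3-epoxybutanal
Product: 15 (2S,3S)-2-(2,2-dibromoethenyl)-3-methyloxirane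
Conditions: CBr4 (2 equiv), PPh3 (4 equiv), Et3N (1 equiv), CH2Cl2, −60 °C → 0 °C
Reagents that add atoms: carbon tetrabromide, BrC(Br)(Br)Br
Why: Ramirez dibromoolefination (first stage of the Corey–Fuchs homologation), a Wittig-type reaction of the dibromomethylene ylide in the triethylamine-buffered variant used for acid-sensitive epoxy aldehydes, leaves both stereocentres untouched and gives a far less volatile intermediate.

Step 10
Reactants: 15 (2S,3S)-2-(2,2-dibromoethenyl)-3-methyloxirane
Product: 18 (4S,5S)-4,5-epoxyhex-2-ynoic acid, via lithium acetylide 16 (not isolated), via lithium carboxylate 17 (not isolated)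
Conditions: n-BuLi (2.1 equiv), THF, −78 °C; dry CO2, −78 → −20 °C; cold aq KHSO4, EtOAc extraction, used at once
Reagents that add atoms: carbon dioxide, O=C=O
Why: Second stage of the Corey–Fuchs sequence (Br/Li exchange, loss of LiBr with Fritsch–Buttenberg–Wiechell-type 1,2-shift, deprotonation) followed by carboxylation of the acetylide, which at −78 °C outruns attack of butyllithium on the epoxide, and the linear alkyne holds the carboxyl group away from C4 so that no butenolide can form.

Step 11
Reactants: 11 4,4'',5',6'-tetrakis(tert-butyldimethylsilyloxy)-1,1':4',1''-terphenyl-2',3'-diol; 18 (4S,5S)-4,5-epoxyhex-2-ynoic acid (2.6 equiv)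
Product: 19 4,4'',5',6'-tetrakis(tert-butyldimethylsilyloxy)-1,1':4',1''-terphenyl-2',3'-diyl bis[(4S,5S)-4,5-epoxyhex-2-ynoate]
Conditions: DCC (2.6 equiv), DMAP (0.2 equiv), CH2Cl2, −20 → 0 °C, under Ar
Reagents that add atoms: none
Why: Steglich esterification, the usual entry to aryl 2-alkynoates, in which the slim and highly electrophilic activated ynoate reaches both aryl-flanked hydroxyls (the only nucleophiles present), while excess acyl donor, low temperature and little DMAP disfavour conjugate addition to the triple bond.

Step 12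
Reactants: 19 4,4'',5',6'-tetrakis(tert-butyldimethylsilyloxy)-1,1':4',1''-terphenyl-2',3'-diyl bis[(4S,5S)-4,5-epoxyhex-2-ynoate]
Product: 20 4,4'',5',6'-tetrakis(tert-butyldimethylsilyloxy)-1,1':4',1''-terphenyl-2',3'-diyl bis[(2Z,4S,5S)-4,5-epoxyhex-2-enoate]
Conditions: H2 (1 atm), Lindlar catalyst (Pd/CaCO3, Pb), quinoline, EtOAc, rt, stopped after two equivalents of H2
Reagents that add atoms: none
Why: Lindlar semihydrogenation, known both for alkynyl epoxides and for 2-ynoates, adds H2 in syn fashion from the poisoned palladium surface and so sets both Z alkenes, with quinoline and control of the uptake guarding against over-reduction and allylic C–O hydrogenolysis.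

Step 13
Reactants: 20 4,4'',5',6'-tetrakis(tert-butyldimethylsilyloxy)-1,1':4',1''-terphenyl-2',3'-diyl bis[(2Z,4S,5S)-4,5-epoxyhex-2-enoate]
Product: 21 4,4'',5',6'-tetrahydroxy-1,1':4',1''-terphenyl-2',3'-diyl bis[(2Z,4S,5S)-4,5-epoxyhex-2-enoate] (CNP0249450.1)
Conditions: Et3N·3HF (excess), THF, 0 °C → rt, plastic vessel, under Ar; pH 7 buffer work-up
Reagents that add atoms: none
Why: Fluoride-driven cleavage of aryl silyl ethers with a nearly neutral amine–HF complex, chosen because strongly acidic HF–pyridine can open a vinyl epoxide to a fluorohydrin and unbuffered TBAF would release phenoxides that attack the aryl esters, while intramolecular acyl migration is excluded since every ester oxygen is separated from the nearest hydroxyl by an aryl-bearing carbon.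

Compound list
1 | 3,4-bis(benzyloxy)benzaldehyde | O=Cc1ccc(OCc2ccccc2)c(OCc2ccccc2)c1 | starting material
2 | 3,4-bis(benzyloxy)phenyl formate | O=COc1ccc(OCc2ccccc2)c(OCc2ccccc2)c1 | intermediate
3 | 3,4-bis(benzyloxy)phenol | Oc1ccc(OCc2ccccc2)c(OCc2ccccc2)c1 | intermediate
4 | 4,5-bis(benzyloxy)cyclohexa-3,5-diene-1,2-dione | O=C1C=C(OCc2ccccc2)C(OCc2ccccc2)=CC1=O | intermediate
5 | 4,5-bis(benzyloxy)benzene-1,2-diol | Oc1cc(OCc2ccccc2)c(OCc2ccccc2)cc1O | intermediate
6 | 1,2-bis(benzyloxy)-4,5-bis(tert-butyldimethylsilyloxy)benzene | CC(C)(C)[Si](C)(C)Oc1cc(OCc2ccccc2)c(OCc2ccccc2)cc1O[Si](C)(C)C(C)(C)C | intermediate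
7 | 1,2-bis(benzyloxy)-3,6-dibromo-4,5-bis(tert-butyldimethylsilyloxy)benzene | Brc1c(OCc2ccccc2)c(OCc2ccccc2)c(Br)c(O[Si](C)(C)C(C)(C)C)c1O[Si](C)(C)C(C)(C)C | intermediate
8 | 4-(tert-butyldimethylsilyloxy)phenylboronic acid | CC(C)(C)[Si](C)(C)Oc1ccc(B(O)O)cc1 | starting material
9 | 2,3-bis(benzyloxy)-4-bromo-4',5,6-tris(tert-butyldimethylsilyloxy)-1,1'-biphenyl | Brc1c(OCc2ccccc2)c(OCc2ccccc2)c(-c2ccc(O[Si](C)(C)C(C)(C)C)cc2)c(O[Si](C)(C)C(C)(C)C)c1O[Si](C)(C)C(C)(C)C | intermediate
10 | 2',3'-bis(benzyloxy)-4,4'',5',6'-tetrakis(tert-butyldimethylsilyloxy)-1,1':4',1''-terphenyl | CC(C)(C)[Si](C)(C)Oc1ccc(cc1)-c1c(OCc2ccccc2)c(OCc2ccccc2)c(-c2ccc(O[Si](C)(C)C(C)(C)C)cc2)c(O[Si](C)(C)C(C)(C)C)c1O[Si](C)(C)C(C)(C)C | intermediate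
11 | 4,4'',5',6'-tetrakis(tert-butyldimethylsilyloxy)-1,1':4',1''-terphenyl-2',3'-diol | CC(C)(C)[Si](C)(C)Oc1ccc(cc1)-c1c(O)c(O)c(-c2ccc(O[Si](C)(C)C(C)(C)C)cc2)c(O[Si](C)(C)C(C)(C)C)c1O[Si](C)(C)C(C)(C)C | intermediate
12 | (E)-but-2-en-1-ol | C/C=C/CO | starting material
13 | (2S,3S)-2,3-epoxybutan-1-ol | C[C@@H]1O[C@H]1CO | intermediate
14 | (2R,3S)-2,3-epoxybutanal | C[C@@H]1O[C@H]1C=O | intermediate
15 | (2S,3S)-2-(2,2-dibromoethenyl)-3-methyloxirane | C[C@@H]1O[C@H]1C=C(Br)Br | intermediate
16 | lithium [(2S,3S)-3-methyloxiran-2-yl]acetylide | C[C@@H]1O[C@H]1C#C[Li] | intermediate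
17 | lithium (4S,5S)-4,5-epoxyhex-2-ynoate | C[C@@H]1O[C@H]1C#CC(=O)[O-].[Li+] | intermediate
18 | (4S,5S)-4,5-epoxyhex-2-ynoic acid | C[C@@H]1O[C@H]1C#CC(=O)O | intermediate
19 | tetra-TBS terphenyl-2',3'-diyl bis[(4S,5S)-4,5-epoxyhex-2-ynoate] | C[C@@H]1O[C@H]1C#CC(=O)Oc1c(OC(=O)C#C[C@@H]2O[C@H]2C)c(-c2ccc(O[Si](C)(C)C(C)(C)C)cc2)c(O[Si](C)(C)C(C)(C)C)c(O[Si](C)(C)C(C)(C)C)c1-c1ccc(O[Si](C)(C)C(C)(C)C)cc1 | intermediate
20 | tetra-TBS terphenyl-2',3'-diyl bis[(2Z,4S,5S)-4,5-epoxyhex-2-enoate] | C[C@@H]1O[C@H]1/C=C\C(=O)Oc1c(OC(=O)/C=C\[C@@H]2O[C@H]2C)c(-c2ccc(O[Si](C)(C)C(C)(C)C)cc2)c(O[Si](C)(C)C(C)(C)C)c(O[Si](C)(C)C(C)(C)C)c1-c1ccc(O[Si](C)(C)C(C)(C)C)cc1 | intermediate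
21 | 4,4'',5',6'-tetrahydroxy-1,1':4',1''-terphenyl-2',3'-diyl bis[(2Z,4S,5S)-4,5-epoxyhex-2-enoate] | C[C@@H]1O[C@H]1/C=C\C(=O)Oc1c(OC(=O)/C=C\[C@@H]2O[C@H]2C)c(-c2ccc(O)cc2)c(O)c(O)c1-c1ccc(O)cc1 | target

Total step count: 13. Longest linear sequence: 9 steps (steps 1–6, then 11–13). The side chain takes steps 7–10.

Steps most likely to fail

**Step 5.**
- What may go wrong: the reaction may stall after the first coupling. The hindered, electron-rich aryl–palladium species may undergo hydrodebromination. Boronic acid 8 may protodeboronate, and the base may strip aryl silyl groups.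
- Fallback: a base-free and water-free Negishi coupling that forms the same two bonds, setting out from 7.
- Commercial tert-butyl(4-bromophenoxy)dimethylsilane (CC(C)(C)[Si](C)(C)Oc1ccc(Br)cc1) would be converted with n-BuLi in THF at −78 °C into [4-(tert-butyldimethylsilyloxy)phenyl]lithium F1.
- Transmetalation with ZnCl2 would give [4-(tert-butyldimethylsilyloxy)phenyl]zinc chloride F2.
- F2 would be coupled twice with 7 under Pd/SPhos in THF at 50–60 °C. The route is rejoined at 10.

**Step 11.**
- What may go wrong: the strongly acidic ynoic acid may open its own epoxide before activation. After the first acylation, the neighbouring phenol or DMAP may add in conjugate fashion to the activated triple bond.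
- Fallback: the acyl chain is built on the arene by olefination, setting out from 11 and from aldehyde 14.
- Mild saponification of commercial methyl bis(2,2,2-trifluoroethyl)phosphonoacetate would give 2-[bis(2,2,2-trifluoroethoxy)phosphoryl]acetic acid F3.
- DCC coupling of F3 with 11 would give the terphenyl-2',3'-diyl bis(phosphonoacetate) F4.
- A twofold Still–Gennari olefination of F4 with 14 (KHMDS, 18-crown-6, THF, −78 °C) would set both Z alkenes directly. The route is rejoined at 20, bypassing 18, 19 and the semihydrogenation.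

**Step 12.**
- What may go wrong: the enoates may be over-reduced, the allylic epoxide C–O bond may be cleaved by hydrogenolysis, and the two alkynes of a precious late intermediate may react at unequal rates.
- Fallback: the semihydrogenation is moved to the small, monofunctional acid, setting out from 18.
- Lindlar reduction of 18 would give (2Z,4S,5S)-4,5-epoxyhex-2-enoic acid F5. F5 would be kept cold and used immediately, because cyclisation of the carboxyl group onto C4 is its decay path.
- Carbodiimide coupling of F5 with 11 rejoins the route at 20, so the terphenyl diester never meets palladium and hydrogen.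

Further compounds
F1 | step 5 | [4-(tert-butyldimethylsilyloxy)phenyl]lithium | CC(C)(C)[Si](C)(C)Oc1ccc([Li])cc1
F2 | step 5 | [4-(tert-butyldimethylsilyloxy)phenyl]zinc chloride | CC(C)(C)[Si](C)(C)Oc1ccc([Zn]Cl)cc1
F3 | step 11 | 2-[bis(2,2,2-trifluoroethoxy)phosphoryl]acetic acid | O=C(O)CP(=O)(OCC(F)(F)F)OCC(F)(F)F
F4 | step 11 | 4,4'',5',6'-tetrakis(tert-butyldimethylsilyloxy)-1,1':4',1''-terphenyl-2',3'-diyl bis{2-[bis(2,2,2-trifluoroethoxy)phosphoryl]acetate} | O=C(CP(=O)(OCC(F)(F)F)OCC(F)(F)F)Oc1c(OC(=O)CP(=O)(OCC(F)(F)F)OCC(F)(F)F)c(-c2ccc(O[Si](C)(C)C(C)(C)C)cc2)c(O[Si](C)(C)C(C)(C)C)c(O[Si](C)(C)C(C)(C)C)c1-c1ccc(O[Si](C)(C)C(C)(C)C)cc1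
F5 | step 12 | (2Z,4S,5S)-4,5-epoxyhex-2-enoic acid | C[C@@H]1O[C@H]1/C=C\C(=O)O
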